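## Retrosynthetic overview
1. The acrylic acid comes from a 2-(hydroxymethyl)vinyl group (MnO2, then NaClO2), carried through the route as its TIPS ether.
2. The only ring, the 3,6-dihydro-2H-pyran, is closed by ring-closing metathesis (C4=C5) after all fragments have been joined.
3. The O1–C6 bond comes from a Williamson etherification of a chiral homoallylic alcohol (fragment A) with a C19 2-substituted allylic bromide (fragment B).
4. The key C2–C3 bond and the only stereocentre come from an intermolecular Brown asymmetric carbonyl allylation of 2-(TIPSO-methyl)acrolein with an allyl-B(Ipc)2 reagent.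
5. Fragment B comes from (2E,6E)-farnesyl bromide and the dianion of methallyl alcohol.

Assumption: the single stereocentre (ring C2) reads as R from the SMILES, and commercial (2E,6E)-farnesol of high isomeric purity supplies both E alkenes unchanged.

## Route

Step 1
Reactants: 1 2-methylidenepropane-1,3-diol
Product: 2 2-({[tri(propan-2-yl)silyl]oxy}methyl)prop-2-en-1-ol
Conditions: TIPSCl (1.0 equiv), imidazole (1.5 equiv), 1 (3 equiv), CH2Cl2/DMF 4:1, 0 °C to rt
Reagents that add atoms: chlorotri(propan-2-yl)silane (TIPSCl), CC(C)[Si](Cl)(C(C)C)C(C)C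
Why: Statistical monosilylation of a symmetric diol used in excess stops at the mono-ether, and TIPS is chosen because it does not migrate to a neighbouring alkoxide and survives the later basic and oxidative steps.

Step 2
Reactants: 2 2-({[tri(propan-2-yl)silyl]oxy}methyl)prop-2-en-1-ol
Product: 3 2-({[tri(propan-2-yl)silyl]oxy}methyl)prop-2-enal
Conditions: activated MnO2 (15 equiv), CH2Cl2, rt, filter through Celite
Reagents that add atoms: none
Why: The MnO2 allylic oxidation is neutral, stops at the aldehyde and leaves the silyl ether and the sensitive 2-substituted acrolein intact.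

Step 3 (key step)
Reactants: 3 2-({[tri(propan-2-yl)silyl]oxy}methyl)prop-2-enal; 4 allylmagnesium bromide; 5 (+)-B-methoxydiisopinocampheylborane, (+)-Ipc2BOMe, of the (−)-α-pinene series
Product: 8 (3R)-2-({[tri(propan-2-yl)silyl]oxy}methyl)hexa-1,5-dien-3-ol, via allylborane 6 (not isolated), via borinate ester 7 (not isolated)
Conditions: 5 (1.3 equiv), 4 (1.25 equiv, 1 M in Et2O), Et2O, 0 °C to rt, 1 h; 3, −78 °C, 3 h; then 3 M NaOH, 30% H2O2, 0 °C to rt
Reagents that add atoms: allylmagnesium bromide (compound 4, already counted as a reactant), C=CC[Mg]Br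
Why: In this Brown asymmetric allylboration (carbonyl allylation) the closed chair transition state with the isopinocampheyl groups of the (−)-α-pinene series delivers the allyl group to the Re face of the enal in pure 1,2 mode and sets the carbinol carbon (future ring C2) as R, typically in 90% ee or better for 2-substituted acroleins, and alkaline H2O2 then cleaves the borinate without touching TIPS.

Step 4
Reactants: 9 (2E,6E)-farnesol
Product: 10 (2E,6E)-1-bromo-3,7,11-trimethyldodeca-2,6,10-triene (farnesyl bromide)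
Conditions: PBr3 (0.4 equiv), Et2O, −10 °C to 0 °C, 45 min, used crude
Reagents that add atoms: phosphorus tribromide PBr3, BrP(Br)Br
Why: Bromide displaces the phosphite ester in an SN2 reaction at low temperature, which converts the primary allylic alcohol without allylic transposition or loss of E geometry.

Step 5
Reactants: 10 (2E,6E)-farnesyl bromide; 11 2-methylprop-2-en-1-ol (methallyl alcohol)
Product: 13 (5E,9E)-6,10,14-trimethyl-2-methylidenepentadeca-5,9,13-trien-1-ol, via dilithio dianion 12 (not isolated)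
Conditions: 11 (1.6 equiv), n-BuLi (3.3 equiv), TMEDA (3.3 equiv), Et2O/hexanes, 0 °C to rt, 20 h; 10 (1.0 equiv), THF, −78 °C to 0 °C; H2O
Reagents that add atoms: none
Why: In this dianion alkylation the allyllithium carbon, far more nucleophilic than the alkoxide, attacks the primary allylic bromide in SN2 mode, and because both ends of the 2-(oxidomethyl)allyl anion are equivalent only one constitution can form.

Step 6
Reactants: 13 (5E,9E)-6,10,14-trimethyl-2-methylidenepentadeca-5,9,13-trien-1-ol
Product: 14 (6E,10E)-14-(bromomethyl)-2,6,10-trimethylpentadeca-2,6,10,14-tetraene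
Conditions: CBr4 (1.2 equiv), PPh3 (1.25 equiv), CH2Cl2, 0 °C, 1 h; pentane trituration
Reagents that add atoms: carbon tetrabromide, BrC(Br)(Br)Br
Why: The Appel reaction runs under neutral conditions that spare the acid-sensitive polyene, and SN2 and SN2' attack on this 2-substituted allyl system give the same bromide.

Step 7
Reactants: 8 (3R)-2-({[tri(propan-2-yl)silyl]oxy}methyl)hexa-1,5-dien-3-ol; 14 (6E,10E)-14-(bromomethyl)-2,6,10-trimethylpentadeca-2,6,10,14-tetraene
Product: 16 (3R)-3-{[(5E,9E)-6,10,14-trimethyl-2-methylidenepentadeca-5,9,13-trien-1-yl]oxy}-2-({[tri(propan-2-yl)silyl]oxy}methyl)hexa-1,5-diene, via sodium alkoxide 15 (not isolated)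
Conditions: NaH (1.3 equiv), THF/DMF 4:1, 0 °C, 30 min; 14 (1.15 equiv), Bu4NI (0.1 equiv), 0 °C to rt
Reagents that add atoms: none
Why: This Williamson ether synthesis uses a reactive primary allylic bromide, the C–O bond at the stereocentre is not broken so R is retained, and the bulky TIPS group stays on the primary oxygen.

Step 8
Reactants: 16 the bis-allylic ether from step 7
Product: 17 (2R)-2-(3-{[tri(propan-2-yl)silyl]oxy}prop-1-en-2-yl)-5-[(3E,7E)-4,8,12-trimethyltrideca-3,7,11-trien-1-yl]-3,6-dihydro-2H-pyran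
Conditions: second-generation Grubbs catalyst RuCl2(=CHPh)(PCy3)(H2IMes) (5 mol %), 1,4-benzoquinone (10 mol %), CH2Cl2 (5 mM), reflux, argon sparge
Reagents that add atoms: none
Why: In this ring-closing metathesis the catalyst loads on the only monosubstituted alkene and closes the six-membered ring onto the nearby 1,1-disubstituted alkene, whereas the hindered silyloxymethyl-vinyl group (cyclobutene or tetrasubstituted dihydrofuran) and the trisubstituted chain alkenes (rings of nine or more members) offer no competitive closure, and C2 is untouched.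

Step 9
Reactants: 17 the TIPS-protected dihydropyran
Product: 18 2-{(2R)-5-[(3E,7E)-4,8,12-trimethyltrideca-3,7,11-trien-1-yl]-3,6-dihydro-2H-pyran-2-yl}prop-2-en-1-ol
Conditions: TBAF (1.3 equiv), THF, 0 °C to rt; H2O
Reagents that add atoms: none
Why: Fluoride-induced desilylation is driven by the strong Si–F bond and is orthogonal to the allylic ether and to all alkenes.

Step 10
Reactants: 18 the allylic alcohol
Product: 19 2-{(2R)-5-[(3E,7E)-4,8,12-trimethyltrideca-3,7,11-trien-1-yl]-3,6-dihydro-2H-pyran-2-yl}prop-2-enal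
Conditions: activated MnO2 (20 equiv), CH2Cl2, rt
Reagents that add atoms: none
Why: The MnO2 allylic oxidation is neutral, and the C2–H is not acidified because the carbonyl sits on the central carbon of the allyl system, so neither epimerisation nor alkene migration occurs.

Step 11
Reactants: 19 the enal
Product: 20 2-{(2R)-5-[(3E,7E)-4,8,12-trimethyltrideca-3,7,11-trien-1-yl]-3,6-dihydro-2H-pyran-2-yl}prop-2-enoic acid (target)
Conditions: NaClO2 (3 equiv), NaH2PO4 (4 equiv), 2-methylbut-2-ene (30 equiv), t-BuOH/H2O 4:1, 0 °C to rt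
Reagents that add atoms: sodium chlorite NaClO2, [Na+].[O-]Cl=O
Why: The Pinnick oxidation converts the enal to the acid at about pH 4 without conjugate addition or loss of the alkoxy group, and the large excess of 2-methylbut-2-ene traps HOCl before it can reach the chain alkenes.

## Compound list
1 | 2-methylidenepropane-1,3-diol | C=C(CO)CO | starting material
2 | 2-({[tri(propan-2-yl)silyl]oxy}methyl)prop-2-en-1-ol | C=C(CO)CO[Si](C(C)C)(C(C)C)C(C)C | intermediate
3 | 2-({[tri(propan-2-yl)silyl]oxy}methyl)prop-2-enal | C=C(C=O)CO[Si](C(C)C)(C(C)C)C(C)C | intermediate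
4 | allylmagnesium bromide | C=CC[Mg]Br | starting material
5 | (+)-B-methoxydiisopinocampheylborane, (−)-α-pinene series | COB([C@H]1C[C@H]2C[C@@H]([C@@H]1C)C2(C)C)[C@H]1C[C@H]2C[C@@H]([C@@H]1C)C2(C)C | starting material
6 | B-allyldiisopinocampheylborane, (−)-α-pinene series | C=CCB([C@H]1C[C@H]2C[C@@H]([C@@H]1C)C2(C)C)[C@H]1C[C@H]2C[C@@H]([C@@H]1C)C2(C)C | intermediate (not isolated)
7 | diisopinocampheylborinate ester of 8 | C=CC[C@@H](OB([C@H]1C[C@H]2C[C@@H]([C@@H]1C)C2(C)C)[C@H]1C[C@H]2C[C@@H]([C@@H]1C)C2(C)C)C(=C)CO[Si](C(C)C)(C(C)C)C(C)C | intermediate (not isolated)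
8 | (3R)-2-({[tri(propan-2-yl)silyl]oxy}methyl)hexa-1,5-dien-3-ol | C=CC[C@@H](O)C(=C)CO[Si](C(C)C)(C(C)C)C(C)C | intermediate
9 | (2E,6E)-farnesol | OC/C=C(\C)CC/C=C(\C)CCC=C(C)C | starting material
10 | (2E,6E)-farnesyl bromide | BrC/C=C(\C)CC/C=C(\C)CCC=C(C)C | intermediate
11 | 2-methylprop-2-en-1-ol | C=C(C)CO | starting material
12 | dilithio dianion of 11 | [Li]CC(=C)CO[Li] | intermediate (not isolated)
13 | (5E,9E)-6,10,14-trimethyl-2-methylidenepentadeca-5,9,13-trien-1-ol | C=C(CO)CC/C=C(\C)CC/C=C(\C)CCC=C(C)C | intermediate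
14 | (6E,10E)-14-(bromomethyl)-2,6,10-trimethylpentadeca-2,6,10,14-tetraene | C=C(CBr)CC/C=C(\C)CC/C=C(\C)CCC=C(C)C | intermediate
15 | sodium alkoxide of 8 | C=CC[C@@H]([O-])C(=C)CO[Si](C(C)C)(C(C)C)C(C)C.[Na+] | intermediate (not isolated)
16 | (3R)-bis-allylic ether (metathesis precursor) | C=CC[C@@H](OCC(=C)CC/C=C(\C)CC/C=C(\C)CCC=C(C)C)C(=C)CO[Si](C(C)C)(C(C)C)C(C)C | intermediate
17 | (2R)-TIPS-protected dihydropyran | C=C(CO[Si](C(C)C)(C(C)C)C(C)C)[C@H]1CC=C(CC/C=C(\C)CC/C=C(\C)CCC=C(C)C)CO1 | intermediate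
18 | (2R)-dihydropyranyl allylic alcohol | C=C(CO)[C@H]1CC=C(CC/C=C(\C)CC/C=C(\C)CCC=C(C)C)CO1 | intermediate
19 | (2R)-dihydropyranyl enal | C=C(C=O)[C@H]1CC=C(CC/C=C(\C)CC/C=C(\C)CCC=C(C)C)CO1 | intermediate
20 | 2-{(2R)-5-[(3E,7E)-4,8,12-trimethyltrideca-3,7,11-trien-1-yl]-3,6-dihydro-2H-pyran-2-yl}prop-2-enoic acid | C=C(C(=O)O)[C@H]1CC=C(CC/C=C(\C)CC/C=C(\C)CCC=C(C)C)CO1 | target

## Step count and risk
Total steps: 11. Longest linear sequence: 8 steps (1 → 2 → 3 → 8 → 16 → 17 → 18 → 19 → 20). The side-chain branch 9 → 10 → 13 → 14 → 16 → 20 is equally long.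

**Step 3.** The risks are the level of ee with a small, polymerisable enal and the separation from isopinocampheol. The fallback sets out from 3 and comes back at 8.
- Add allylmagnesium bromide 4 directly to 3 (THF, −78 °C) to obtain racemic 2-({[tri(propan-2-yl)silyl]oxy}methyl)hexa-1,5-dien-3-ol F1.
- Resolve it by Sharpless kinetic resolution: Ti(OiPr)4, L-(+)-diisopropyl tartrate, t-BuOOH (0.6 equiv), 4 Å sieves, CH2Cl2, −20 °C.
- The S enantiomer is epoxidised at its allylic 1,1-disubstituted alkene to the much more polar (1S)-1-[(2S)-2-({[tri(propan-2-yl)silyl]oxy}methyl)oxiran-2-yl]but-3-en-1-ol F2.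
- The slow-reacting R alcohol 8 is recovered (50% at most) in very high ee. The same treatment polishes 8 of insufficient ee from the allylboration.

**Step 5.** The risks are incomplete dianion formation, halogen–metal exchange or Wurtz coupling of 10, and some SN2' attack. The fallback sets out from 10 and comes back at 13.
- Alkylate the sodium enolate of ethyl acetoacetate (NaOEt, EtOH, 0 °C to rt) with 10 to give ethyl (4E,8E)-2-acetyl-5,9,13-trimethyltetradeca-4,8,12-trienoate F3.
- Saponify and decarboxylate (aq. KOH, MeOH, reflux, then acidify and warm) to (5E,9E)-6,10,14-trimethylpentadeca-5,9,13-trien-2-one F4.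
- Convert the ketone with dimethylsulfonium methylide (Me3SI, NaH, DMSO/THF, Corey–Chaykovsky) into racemic 2-methyl-2-[(3E,7E)-4,8,12-trimethyltrideca-3,7,11-trien-1-yl]oxirane F5.
- Isomerise the epoxide with LiNEt2 (Et2O/hexanes, reflux). The base removes a proton from the less hindered methyl group and delivers the 2-methylidene alcohol 13.

**Step 8.** The risks are slow closure onto a 1,1-disubstituted alkene, attack of the catalyst on the chain alkenes, and alkene isomerisation. The fallback closes the ring before the polyene is present. It sets out from 8, with 10 as the chain source, and comes back at 17.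
- Etherify 8 with excess 3-chloro-2-(chloromethyl)prop-1-ene (NaH, Bu4NI, THF/DMF) to (3R)-3-{[2-(chloromethyl)prop-2-en-1-yl]oxy}-2-({[tri(propan-2-yl)silyl]oxy}methyl)hexa-1,5-diene F6.
- Close it with the second-generation Grubbs catalyst RuCl2(=CHPh)(PCy3)(H2IMes) to (2R)-5-(chloromethyl)-2-(3-{[tri(propan-2-yl)silyl]oxy}prop-1-en-2-yl)-3,6-dihydro-2H-pyran F7.
- Separately, treat 10 with PhSO2Na (DMF, rt) to give {[(2E,6E)-3,7,11-trimethyldodeca-2,6,10-trien-1-yl]sulfonyl}benzene F8.
- Lithiate F8 (n-BuLi, THF/DMPU, −78 °C) and alkylate it with F7 to obtain the (2R)-dihydropyran carrying a 2-(phenylsulfonyl)-(3E,7E)-4,8,12-trimethyltrideca-3,7,11-trien-1-yl chain at C5 (epimers at the sulfonyl carbon) F9.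
- Remove the sulfone reductively with PdCl2(dppp) (5 mol %) and LiHBEt3 (THF, 0 °C). The zerovalent palladium formed in the flask ionises only the allylic sulfone, and hydride delivery keeps the position and E geometry of the alkene, giving 17.

## Further compounds
F1 | step 3 | racemic 2-({[tri(propan-2-yl)silyl]oxy}methyl)hexa-1,5-dien-3-ol | C=CCC(O)C(=C)CO[Si](C(C)C)(C(C)C)C(C)C
F2 | step 3 | (1S)-1-[(2S)-2-({[tri(propan-2-yl)silyl]oxy}methyl)oxiran-2-yl]but-3-en-1-ol | C=CC[C@H](O)[C@@]1(CO[Si](C(C)C)(C(C)C)C(C)C)CO1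
F3 | step 5 | ethyl (4E,8E)-2-acetyl-5,9,13-trimethyltetradeca-4,8,12-trienoate (racemic) | CCOC(=O)C(C(C)=O)C/C=C(\C)CC/C=C(\C)CCC=C(C)C
F4 | step 5 | (5E,9E)-6,10,14-trimethylpentadeca-5,9,13-trien-2-one | CC(=O)CC/C=C(\C)CC/C=C(\C)CCC=C(C)C
F5 | step 5 | 2-methyl-2-[(3E,7E)-4,8,12-trimethyltrideca-3,7,11-trien-1-yl]oxirane (racemic) | CC1(CC/C=C(\C)CC/C=C(\C)CCC=C(C)C)CO1
F6 | step 8 | (3R)-3-{[2-(chloromethyl)prop-2-en-1-yl]oxy}-2-({[tri(propan-2-yl)silyl]oxy}methyl)hexa-1,5-diene | C=CC[C@@H](OCC(=C)CCl)C(=C)CO[Si](C(C)C)(C(C)C)C(C)C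
F7 | step 8 | (2R)-5-(chloromethyl)-2-(3-{[tri(propan-2-yl)silyl]oxy}prop-1-en-2-yl)-3,6-dihydro-2H-pyran | C=C(CO[Si](C(C)C)(C(C)C)C(C)C)[C@H]1CC=C(CCl)CO1
F8 | step 8 | {[(2E,6E)-3,7,11-trimethyldodeca-2,6,10-trien-1-yl]sulfonyl}benzene | O=S(=O)(C/C=C(\C)CC/C=C(\C)CCC=C(C)C)c1ccccc1
F9 | step 8 | (2R)-dihydropyran with a 2-(phenylsulfonyl)-(3E,7E)-4,8,12-trimethyltrideca-3,7,11-trien-1-yl chain at C5 (epimers at the sulfonyl carbon) | C=C(CO[Si](C(C)C)(C(C)C)C(C)C)[C@H]1CC=C(CC(/C=C(\C)CC/C=C(\C)CCC=C(C)C)S(=O)(=O)c2ccccc2)CO1
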